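Remark on the chemistry: atoms carry germacrane numbers (ring C1–C10, C11 on C7, C12 lactone carbonyl, C13 acetoxymethyl carbon, C14 on C10, C15 on C4); the SMILES is read as 1R,4R,5R,6S,8S,10R, that is 8α,13-diacetoxy-1β,10α:4α,5β-diepoxygermacr-7(11)-en-12,6α-olide with two trans epoxides. TBSO stands for tert-butyldimethylsilyloxy.

## Structural features

The target is a germacranolide: a ten-membered carbocycle C1–C10 fused through C6–C7 to a butenolide (O–C6, C7=C11, C12=O), with C13H2OAc on C11 and an acetoxy group on C8. Two trans, trisubstituted epoxides sit at C1–C10 and C4–C5 (methyl groups on C10 and C4); they are the oxidised form of an E,E-1,5-diene held in the ring. The six stereocentres are C1, C10, C4, C5, C6 and C8; C4, C5 and C6 are contiguous, and C6 and C8 flank the sp2 carbon C7. Fragile elements are the epoxides (acid, transannular opening), the two allylic acetates, the acidic C6–H at the γ-position of the butenolide, and, before epoxidation, the 1,5-diene (Cope rearrangement on heating). The real difficulty is the strained ten-membered ring with its two E-trisubstituted units, together with the tetrasubstituted C7=C11 olefin whose four substituents (C6, C8, C12, C13) are all oxygenated. The key step exploits the fact that O–C8–C7=C11–C13–O is a cis-2-ene-1,4-diol: it is the 1,4-dioxygenation product of a diene C8=C7–C11=C13 with C7=C8 inside the ring and C11=C13H2 outside, which is exactly the diene that an exo ring-closing enyne metathesis between a C8=C13 vinyl group and a C7≡C11 alkyne produces. The second cis-ene-1,4-dioxygen array, O–C6–C7=C11–C12–O, then closes to the lactone by oxidation, and C6 is a propargylic carbinol of the acyclic enyne that can be set by asymmetric alkynylation before any ring exists.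

## Logic of the disconnections

20 to 19: the C1–O, C10–O, C4–O and C5–O bonds are cut. Both trans epoxides map onto E-olefins, and one late oxidation avoids carrying epoxides through the route. Four stereocentres disappear and 19 keeps only C6 and C8. The forward step must oxidise the two electron-rich trisubstituted olefins, leave the electron-poor C7=C11 alone, and attack the outer face of each olefin.

19 to 16: the O6–C12 acyl bond is cut and C12 is lowered to the alcohol level. The butenolide is the oxidation product of a cis-2-ene-1,4-diol, so the lactone is replaced by two hydroxyl groups. The forward step must oxidise the primary allylic C12 alcohol in the presence of the secondary C6 alcohol and two acetates.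

16 to 15 to 14: the acetyl C–O bonds at O8 and O13 are cut and the silyl ethers at O6 and O12 restored. This differentiates the two oxygen pairs: O6/O12 come in silylated with the building blocks, O8/O13 are created later and acetylated. The demand is that the acetates stay where they are during desilylation.

14 to 12 (through 13): the C8–O and C13–O bonds are cut, a retro 1,4-dioxygenation. The C8 stereocentre, both acetoxy oxygens and the tetrasubstituted olefin are traded for a 1,3-diene. The forward step must add 1,4 through the s-cis diene, so that C13 ends cis to C8 and C12 cis to C6, choose one face at C8, and ignore the two trisubstituted olefins.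

12 to 11: the ring bond C7=C8 and the bond C11=C13 are cut, and C8=C13 and C7≡C11 are restored, a retro enyne metathesis. The ring opens to an acyclic chain with one stereocentre and no atom is lost. The forward step must close in the exo sense at high dilution and give the Z ring olefin.

11 to 10 to 7 + 8 (through 9): the C6–C7 bond is cut as a carbonyl addition of an alkynyl metal to an enal. Two achiral fragments result. The forward step must be a 1,2-addition that sets C6 by catalyst control.

7 to 6 to 5 to 3 + 4: the C8–C9 allyl–vinyl bond is cut, with adjustment of the oxidation level at C6. The demand is coupling at C9 without allylic transposition or loss of E geometry, with the acetate untouched.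

3 to 2 to 1: the C9–Br and C9–O bonds are cut, leaving allylic functionalisation of the E-methyl group of 1. Both E-olefins of the ring are bought with the starting material. The demand is selectivity for the E-methyl of the terminal olefin.

## Other disconnections considered

Alternative 1: the cut that comes to mind first is C6–C7 together with the lactone C–O bond. The forward key step is a Nozaki–Hiyama–Kishi-type allylation with divalent chromium (CrCl2) of bromo ester aldehyde A1, which closes the ten-membered ring and lactonises to α-methylene lactone A2. This is the standard germacranolide ring closure, but it delivers C7–H and an exocyclic C11=C13 olefin. Reaching 20 would then need dihydroxylation of the enoate, mono-acetylation and dehydration toward C7 after the epoxidation. C6 would be created in the macrocyclisation under conformational control only. The chosen plan sets C6 by a catalyst before the ring exists and obtains C7=C11 and both acetoxy oxygens from one diene.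

Alternative 2: the cut is again C6–C7, made by a [2,3]-Wittig ring contraction of the 13-membered bis-allylic ether A3 to the homoallylic alcohol A4. It needs two ring-forming events (ether macrocyclisation, then contraction) and must discriminate between two allylic O–CH2 groups in the deprotonation. It again ends with C7–H and an exocyclic methylene. The strongly basic conditions exclude esters, so C12 must be carried reduced and several redox steps follow. It is longer, and C6 is controlled only by the ring transition state.

Alternative 3: the cuts are C6–C7, C11–C12 and C12–O6 in one operation. The forward key step is a carbonylative [2+2+1] cyclisation (hetero-Pauson–Khand type) of ynal A5 with Mo(CO)6 or with zerovalent nickel (Ni(cod)2) under CO, which would give 19 directly. This reaction type is established only where a short tether closes a five- or six-membered ring; here the metallacycle would have to form across a ten-membered pre-ring with no thermodynamic bias. The aldehyde is a conjugated enal that invites conjugate pathways with nickel, and C6 would form without an external control element. Enyne metathesis has an intrinsic driving force and puts no stereocentre at stake.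

Key step: step 8

## Route

Step 1
Reactants: 1 geranyl acetate, (2E)-3,7-dimethylocta-2,6-dien-1-yl acetate
Product: 2 (2E,6E)-8-hydroxy-3,7-dimethylocta-2,6-dien-1-yl acetate
Conditions: SeO2 (0.1 equiv), t-BuOOH (70 % aq.), salicylic acid (cat.), CH2Cl2, rt
Reagents that add atoms: tert-butyl hydroperoxide CC(C)(C)OO
Why: Selenium dioxide allylic oxidation (ene reaction, then [2,3]-shift) attacks the E-methyl group of the more electron-rich terminal olefin; the two E-olefins of the future ring come with 1 and are not touched again until step 13.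

Step 2
Reactants: 2 (2E,6E)-8-hydroxy-3,7-dimethylocta-2,6-dien-1-yl acetate
Product: 3 (2E,6E)-8-bromo-3,7-dimethylocta-2,6-dien-1-yl acetate
Conditions: CBr4, PPh3, CH2Cl2, 0 °C
Reagents that add atoms: carbon tetrabromide BrC(Br)(Br)Br
Why: Appel bromination of a primary allylic alcohol under neutral conditions should proceed by SN2 at C9 without allylic transposition; the acetate is inert.

Step 3
Reactants: 3 (2E,6E)-8-bromo-3,7-dimethylocta-2,6-dien-1-yl acetate; 4 tributyl(vinyl)stannane
Product: 5 (2E,6E)-3,7-dimethyldeca-2,6,9-trien-1-yl acetate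
Conditions: Pd2(dba)3 (2.5 mol %), AsPh3 (10 mol %), THF, 40 °C
Reagents that add atoms: none
Why: Stille coupling of an allylic bromide: zerovalent palladium inserts into the C–Br bond much faster than into the allylic acetate and the vinyl group is delivered to the less hindered terminus (C9) of the syn π-allyl complex, so the skipped diene should form with the E-olefin retained.

Step 4
Reactants: 5 (2E,6E)-3,7-dimethyldeca-2,6,9-trien-1-yl acetate
Product: 6 (2E,6E)-3,7-dimethyldeca-2,6,9-trien-1-ol
Conditions: K2CO3, MeOH, rt
Reagents that add atoms: none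
Why: Base-catalysed methanolysis of a primary acetate; nothing else in 5 is base-sensitive.

Step 5
Reactants: 6 (2E,6E)-3,7-dimethyldeca-2,6,9-trien-1-ol
Product: 7 (2E,6E)-3,7-dimethyldeca-2,6,9-trienal
Conditions: TEMPO (10 mol %), PhI(OAc)2, CH2Cl2, rt
Reagents that add atoms: none
Why: Oxoammonium (TEMPO/PhI(OAc)2) oxidation of a primary allylic alcohol stops at the enal and should not isomerise the 2E-olefin or the skipped 6,9-diene.

Step 6
Reactants: 7 (2E,6E)-3,7-dimethyldeca-2,6,9-trienal; 8 tert-butyldimethyl(prop-2-yn-1-yloxy)silane
Product: 10 (4R,5E,9E)-1-[(tert-butyldimethylsilyl)oxy]-6,10-dimethyltrideca-5,9,12-trien-2-yn-4-ol, via methylzinc acetylide 9 (not isolated)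
Conditions: ZnMe2 (3 equiv), ProPhenol ligand (20 mol %, enantiomer giving 4R), Ph3PO (40 mol %), toluene, 4 °C; aq. NH4Cl
Reagents that add atoms: dimethylzinc C[Zn]C (its zinc and methyl group stay only in 9)
Why: Catalytic enantioselective alkynylation of an α,β-unsaturated aldehyde: the dinuclear zinc–ProPhenol complex binds the aldehyde and the alkynylzinc 9 and delivers the alkynyl group to one face of the C6 carbonyl in a 1,2-sense, so C6 (4R in this chain, the future lactone carbinol) is set by the catalyst before any ring exists; 8 supplies C7, C11 and C12.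

Step 7
Reactants: 10 (4R,5E,9E)-1-[(tert-butyldimethylsilyl)oxy]-6,10-dimethyltrideca-5,9,12-trien-2-yn-4-ol
Product: 11 (4R,5E,9E)-1,4-bis[(tert-butyldimethylsilyl)oxy]-6,10-dimethyltrideca-5,9,12-trien-2-yne
Conditions: TBSCl, imidazole, DMF, rt
Reagents that add atoms: tert-butyldimethylsilyl chloride CC(C)(C)[Si](C)(C)Cl
Why: Standard silylation of a secondary alcohol; O6 and O12 now carry the same group, which marks them as the pair that becomes the lactone and keeps them distinct from O8 and O13.

Step 8
Reactants: 11 (4R,5E,9E)-1,4-bis[(tert-butyldimethylsilyl)oxy]-6,10-dimethyltrideca-5,9,12-trien-2-yne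
Product: 12 (6R)-6,12-bis(TBSO)germacra-1(10)E,4E,7Z,11(13)-tetraene, that is (1R,2E,6E,9Z)-1-(TBSO)-10-[3-(TBSO)prop-1-en-2-yl]-3,7-dimethylcyclodeca-2,6,9-triene
Conditions: second-generation Grubbs catalyst RuCl2(=CHPh)(PCy3)(H2IMes) (10 mol %), 1,4-benzoquinone (20 mol %), toluene (0.001 M), 60 °C
Reagents that add atoms: none
Why: Ring-closing enyne metathesis in the exo mode. The ruthenium benzylidene exchanges onto the only monosubstituted olefin (C8=C13); the alkylidene at C8 adds across C7≡C11 to a ruthenacyclobutene that opens to the conjugated vinylcarbene at C11, and this carbene takes the C13 methylene from the vinyl group of the next molecule of 11, so no atom is lost. The closest known reactions are exo-selective enyne ring closures to medium rings and the enyne metathesis of 1,4-dioxygenated but-2-ynes. The ten-membered ring is closed by forming C7=C8 with C11 left outside the ring; the endo alternative would place a bridgehead-type ruthenacyclobutene in an eleven-membered ring and is disfavoured at this ring size. No stereocentre is created: C6 is untouched, and the new ring olefin can only be Z (C6 cis to C9), because a ten-membered ring that already holds two E-olefins cannot hold a third trans double bond. The step needs ring closure to win over intermolecular enyne metathesis and the two trisubstituted olefins to stay inert; high dilution and the irreversibility of the step (an alkyne π-bond is exchanged for a C–C σ-bond, which outweighs the ring strain) secure the first, the low reactivity of trisubstituted olefins toward the ruthenium carbene secures the second, and benzoquinone suppresses hydride-mediated migration of the skipped dienes. The product diene C8=C7–C11=C13 holds in latent form the tetrasubstituted olefin and both acetoxy-bearing carbons of the target.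

Step 9
Reactants: 12 (6R)-6,12-bis(TBSO)germacra-1(10)E,4E,7Z,11(13)-tetraene
Product: 14 (6R,8S)-6,12-bis(TBSO)germacra-1(10)E,4E,7(11)-triene-8,13-diol (C12 cis to C6 across C7=C11), via bis(pinacolboronate) 13 (not isolated)
Conditions: B2pin2, Pt(dba)3 (3 mol %), TADDOL-derived phenylphosphonite (6 mol %, enantiomer giving 8S), THF, 60 °C; then 3 M NaOH, 30 % H2O2, 0 °C to rt
Reagents that add atoms: hydrogen peroxide OO; bis(pinacolato)diboron CC1(C)OB(OC1(C)C)B1OC(C)(C)C(C)(C)O1 (its boron atoms stay only in 13)
Why: Platinum-catalysed enantioselective 1,4-diboration of a 1,3-diene followed by stereoretentive C–B oxidation: zerovalent platinum adds the B–B bond across the s-cis diene, so boron ends on C8 and C13 and the new C7=C11 bond necessarily has C13 cis to C8 and C12 cis to C6. The C8 configuration is set by the face of the diene to which the chiral platinum complex binds (ligand control, next to the allylic C6 silyloxy group), and isolated trisubstituted olefins should not react.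

Step 10
Reactants: 14 (6R,8S)-6,12-bis(TBSO)germacra-1(10)E,4E,7(11)-triene-8,13-diol
Product: 15 (6R,8S)-8,13-diacetoxy-6,12-bis(TBSO)germacra-1(10)E,4E,7(11)-triene
Conditions: Ac2O, pyridine, DMAP (cat.), CH2Cl2, 0 °C to rt
Reagents that add atoms: acetic anhydride CC(=O)OC(C)=O
Why: Nucleophile-catalysed acetylation of one primary and one secondary allylic alcohol; both acetates of the target are now in place and no stereocentre is touched.

Step 11
Reactants: 15 (6R,8S)-8,13-diacetoxy-6,12-bis(TBSO)germacra-1(10)E,4E,7(11)-triene
Product: 16 (6R,8S)-8,13-diacetoxygermacra-1(10)E,4E,7(11)-triene-6,12-diol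
Conditions: HF·pyridine, pyridine, THF, 0 °C to rt
Reagents that add atoms: none
Why: Fluoride-mediated cleavage of both silyl ethers under buffered, non-basic conditions, chosen so that the acetates neither hydrolyse nor migrate to the freed neighbouring hydroxyl groups (O8 to O6, O13 to O12).

Step 12
Reactants: 16 (6R,8S)-8,13-diacetoxygermacra-1(10)E,4E,7(11)-triene-6,12-diol
Product: 19 (6R,8S)-8,13-diacetoxygermacra-1(10)E,4E,7(11)-trien-12,6-olide, via hydroxy enal 17 (not isolated), via lactol 18 (not isolated)
Conditions: TEMPO (20 mol %), PhI(OAc)2 (2.5 equiv), CH2Cl2, rt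
Reagents that add atoms: none
Why: Oxidative lactonisation of a cis-2-ene-1,4-diol: the oxoammonium salt oxidises the primary allylic C12 alcohol much faster than the hindered secondary C6 alcohol, the enal 17 is trapped by O6 as the five-membered lactol 18 (possible only because C12 is cis to C6), and a second oxidation gives the butenolide; C6 and C8 are untouched.

Step 13
Reactants: 19 (6R,8S)-8,13-diacetoxygermacra-1(10)E,4E,7(11)-trien-12,6-olide
Product: 20 (1R,4R,5R,6S,8S,10R)-8,13-diacetoxy-1,10:4,5-diepoxygermacr-7(11)-en-12,6-olide (target)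
Conditions: DMDO (2.4 equiv, acetone), CH2Cl2, −20 °C
Reagents that add atoms: dimethyldioxirane CC1(C)OO1
Why: Electrophilic epoxidation by a neutral dioxirane: the two electron-rich trisubstituted olefins should react and the electron-poor tetrasubstituted butenolide olefin should not. In the crown conformation of the E,E-cyclodecadiene both olefin planes stand roughly perpendicular to the ring with C14 and C15 syn, so only the outer faces are open, and syn oxygen transfer to them gives the trans 1β,10α- and 4α,5β-epoxides (1R,10R,4R,5R), the pattern expected for germacradienolides with this ring fusion. The C6 descriptor changes from R to S only because C5 gains an oxygen.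

## Compound list

1 | geranyl acetate, (2E)-3,7-dimethylocta-2,6-dien-1-yl acetate | CC(C)=CCC/C(C)=C/COC(C)=O | starting material
2 | (2E,6E)-8-hydroxy-3,7-dimethylocta-2,6-dien-1-yl acetate | OC/C(C)=C/CC/C(C)=C/COC(C)=O | intermediate
3 | (2E,6E)-8-bromo-3,7-dimethylocta-2,6-dien-1-yl acetate | BrC/C(C)=C/CC/C(C)=C/COC(C)=O | intermediate
4 | tributyl(vinyl)stannane | C=C[Sn](CCCC)(CCCC)CCCC | starting material
5 | (2E,6E)-3,7-dimethyldeca-2,6,9-trien-1-yl acetate | C=CC/C(C)=C/CC/C(C)=C/COC(C)=O | intermediate
6 | (2E,6E)-3,7-dimethyldeca-2,6,9-trien-1-ol | C=CC/C(C)=C/CC/C(C)=C/CO | intermediate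
7 | (2E,6E)-3,7-dimethyldeca-2,6,9-trienal | C=CC/C(C)=C/CC/C(C)=C/C=O | intermediate
8 | tert-butyldimethyl(prop-2-yn-1-yloxy)silane | C#CCO[Si](C)(C)C(C)(C)C | starting material
9 | methyl{3-[(tert-butyldimethylsilyl)oxy]prop-1-yn-1-yl}zinc | C[Zn]C#CCO[Si](C)(C)C(C)(C)C | intermediate
10 | (4R,5E,9E)-1-[(tert-butyldimethylsilyl)oxy]-6,10-dimethyltrideca-5,9,12-trien-2-yn-4-ol | C=CC/C(C)=C/CC/C(C)=C/[C@@H](O)C#CCO[Si](C)(C)C(C)(C)C | intermediate
11 | (4R,5E,9E)-1,4-bis[(tert-butyldimethylsilyl)oxy]-6,10-dimethyltrideca-5,9,12-trien-2-yne | C=CC/C(C)=C/CC/C(C)=C/[C@@H](O[Si](C)(C)C(C)(C)C)C#CCO[Si](C)(C)C(C)(C)C | intermediate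
12 | (6R)-6,12-bis(TBSO)germacra-1(10)E,4E,7Z,11(13)-tetraene | C=C(CO[Si](C)(C)C(C)(C)C)/C1=C/C/C(C)=C/CC/C(C)=C/[C@H]1O[Si](C)(C)C(C)(C)C | intermediate
13 | (6R,8S)-8,13-bis(4,4,5,5-tetramethyl-1,3,2-dioxaborolan-2-yl)-6,12-bis(TBSO)germacra-1(10)E,4E,7(11)-triene (C12 cis to C6) | CC1(C)OB(C/C(CO[Si](C)(C)C(C)(C)C)=C2\[C@@H](B3OC(C)(C)C(C)(C)O3)C/C(C)=C/CC/C(C)=C/[C@H]2O[Si](C)(C)C(C)(C)C)OC1(C)C | intermediate
14 | (6R,8S)-6,12-bis(TBSO)germacra-1(10)E,4E,7(11)-triene-8,13-diol (C12 cis to C6) | OC/C(CO[Si](C)(C)C(C)(C)C)=C1\[C@@H](O)C/C(C)=C/CC/C(C)=C/[C@H]1O[Si](C)(C)C(C)(C)C | intermediate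
15 | (6R,8S)-8,13-diacetoxy-6,12-bis(TBSO)germacra-1(10)E,4E,7(11)-triene (C12 cis to C6) | CC(=O)OC/C(CO[Si](C)(C)C(C)(C)C)=C1\[C@@H](OC(C)=O)C/C(C)=C/CC/C(C)=C/[C@H]1O[Si](C)(C)C(C)(C)C | intermediate
16 | (6R,8S)-8,13-diacetoxygermacra-1(10)E,4E,7(11)-triene-6,12-diol (C12 cis to C6) | CC(=O)OC/C(CO)=C1\[C@@H](OC(C)=O)C/C(C)=C/CC/C(C)=C/[C@H]1O | intermediate
17 | (6R,8S)-8,13-diacetoxy-6-hydroxygermacra-1(10)E,4E,7(11)-trien-12-al (C12 cis to C6) | CC(=O)OC/C(C=O)=C1\[C@@H](OC(C)=O)C/C(C)=C/CC/C(C)=C/[C@H]1O | intermediate
18 | (6R,8S)-8,13-diacetoxy-6,12-epoxygermacra-1(10)E,4E,7(11)-trien-12-ol (lactol, both C12 epimers) | CC(=O)OCC1=C2[C@@H](OC(C)=O)C/C(C)=C/CC/C(C)=C/[C@H]2OC1O | intermediate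
19 | (6R,8S)-8,13-diacetoxygermacra-1(10)E,4E,7(11)-trien-12,6-olide | CC(=O)OCC1=C2[C@@H](OC(C)=O)C/C(C)=C/CC/C(C)=C/[C@H]2OC1=O | intermediate
20 | (1R,4R,5R,6S,8S,10R)-8,13-diacetoxy-1,10:4,5-diepoxygermacr-7(11)-en-12,6-olide | CC(=O)OCC1=C2[C@@H](OC(C)=O)C[C@@]3(C)O[C@@H]3CC[C@@]3(C)O[C@@H]3[C@H]2OC1=O | target

## Step count and least certain steps

Total step count: 13. Longest linear sequence: 13 steps (1 to 20); 4 and 8 are commercial and enter directly.

Step 8 (key step). The most likely failure is intermolecular enyne metathesis (oligomerisation) outrunning ring closure, because the ten-membered triene is strained. Closure in the endo sense to an eleven-membered isomer and ruthenium-hydride migration of the skipped dienes are further risks. Fallback: change the order of events so that the ring is closed on a chain without E-olefins. Setting out from 11, a two-fold Shi epoxidation (D-fructose-derived ketone, Oxone 2KHSO5·KHSO4·K2SO4, K2CO3, MeCN–dimethoxymethane–water, 0 °C) should oxidise only the two trisubstituted olefins under reagent control and give the bis-epoxy enyne F1. The same enyne ring closure on this more flexible, Cope-inert chain would give the bis-epoxy macrocyclic diene F2. Diboration would give the bis-epoxy bis(pinacolboronate) F3 and, after oxidation, the bis-epoxy diol F4. Acetylation would give the bis-epoxy diacetate F5, and desilylation with TBAF/AcOH the bis-epoxy 6,12-diol F6. TEMPO/PhI(OAc)2 would then lead through the bis-epoxy hydroxy enal F7 and the bis-epoxy lactol F8 to 20, where the fallback rejoins the route and step 13 is no longer needed.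

Step 9. The hindered 1,2,3-trisubstituted diene may not reach the s-cis geometry on platinum, which would lead to 1,2-diboration of the C11=C13 olefin. The chiral ligand and the C6 stereocentre may also be mismatched, giving poor face selectivity at C8. Fallback: a palladium 1,4-oxidation on a tethered diene. Setting out from 12, HF·pyridine would give the diene diol F9, and t-Bu2Si(OTf)2/2,6-lutidine would tie O6 and O12 into the cyclic silylene diene F10, which locks the diene s-cis and fixes C12 cis to C6. A 1,4-diacetoxylation catalysed by divalent palladium (Pd(OAc)2, benzoquinone, LiOAc, AcOH, with or without LiCl to switch between external and internal delivery of the second acetate and so choose the C8 configuration) would give the silylene diacetate F11. HF·pyridine then returns the route at 16.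

Step 6. The β,β-disubstituted enal may add slowly, so that an uncatalysed background addition erodes the enantiomeric purity at C6. Fallback: separate C–C bond formation from stereocontrol. Setting out from 7 and 8, the lithium acetylide F12 (from 8 and n-BuLi, THF, −78 °C) would add to 7 to give the racemic propargylic alcohol F13. MnO2 would oxidise it to the alkynyl ketone F14, and asymmetric transfer hydrogenation with RuCl(p-cymene)[(R,R)-TsDPEN] or its enantiomer in i-PrOH would return the route at 10.

Step 13. Face selectivity at C4=C5, which lies next to C6 and the lactone, may be incomplete, and the first-formed epoxide may open transannularly if any acid is present. Fallback: replace substrate control by reagent control. Setting out from 19, a two-fold Shi epoxidation (chiral dioxirane from the D-fructose-derived ketone and Oxone 2KHSO5·KHSO4·K2SO4 at buffered basic pH) would impose the R,R sense on each olefin independently of the ring conformation and return the route at 20; no new compound is involved.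

## Further compounds

F1 | step 8 | 1,10:4,5-bis-epoxide of 11 (epoxide carbons 1R,10R,4R,5R) | C=CC[C@@]1(C)O[C@@H]1CC[C@@]1(C)O[C@@H]1[C@@H](O[Si](C)(C)C(C)(C)C)C#CCO[Si](C)(C)C(C)(C)C
F2 | step 8 | 1,10:4,5-bis-epoxide of 12 (1R,10R,4R,5R) | C=C(CO[Si](C)(C)C(C)(C)C)/C1=C/C[C@@]2(C)O[C@@H]2CC[C@@]2(C)O[C@@H]2[C@H]1O[Si](C)(C)C(C)(C)C
F3 | step 8 | 1,10:4,5-bis-epoxide of 13 (1R,10R,4R,5R) | CC1(C)OB(C/C(CO[Si](C)(C)C(C)(C)C)=C2\[C@@H](B3OC(C)(C)C(C)(C)O3)C[C@@]3(C)O[C@@H]3CC[C@@]3(C)O[C@@H]3[C@H]2O[Si](C)(C)C(C)(C)C)OC1(C)C
F4 | step 8 | 1,10:4,5-bis-epoxide of 14 (1R,10R,4R,5R) | OC/C(CO[Si](C)(C)C(C)(C)C)=C1\[C@@H](O)C[C@@]2(C)O[C@@H]2CC[C@@]2(C)O[C@@H]2[C@H]1O[Si](C)(C)C(C)(C)C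
F5 | step 8 | 1,10:4,5-bis-epoxide of 15 (1R,10R,4R,5R) | CC(=O)OC/C(CO[Si](C)(C)C(C)(C)C)=C1\[C@@H](OC(C)=O)C[C@@]2(C)O[C@@H]2CC[C@@]2(C)O[C@@H]2[C@H]1O[Si](C)(C)C(C)(C)C
F6 | step 8 | 1,10:4,5-bis-epoxide of 16 (1R,10R,4R,5R) | CC(=O)OC/C(CO)=C1\[C@@H](OC(C)=O)C[C@@]2(C)O[C@@H]2CC[C@@]2(C)O[C@@H]2[C@H]1O
F7 | step 8 | 1,10:4,5-bis-epoxide of 17 (1R,10R,4R,5R) | CC(=O)OC/C(C=O)=C1\[C@@H](OC(C)=O)C[C@@]2(C)O[C@@H]2CC[C@@]2(C)O[C@@H]2[C@H]1O
F8 | step 8 | 1,10:4,5-bis-epoxide of 18 (1R,10R,4R,5R; both C12 epimers) | CC(=O)OCC1=C2[C@@H](OC(C)=O)C[C@@]3(C)O[C@@H]3CC[C@@]3(C)O[C@@H]3[C@H]2OC1O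
F9 | step 9 | (6R)-germacra-1(10)E,4E,7Z,11(13)-tetraene-6,12-diol | C=C(CO)/C1=C/C/C(C)=C/CC/C(C)=C/[C@H]1O
F10 | step 9 | 6,12-O-(di-tert-butylsilanediyl) derivative of F9 | C/C1=C\CC/C(C)=C/[C@H]2O[Si](C(C)(C)C)(C(C)(C)C)OCC(=C)/C2=C/C1
F11 | step 9 | 6,12-O-(di-tert-butylsilanediyl) derivative of 16 | CC(=O)OCC1=C2[C@@H](OC(C)=O)C/C(C)=C/CC/C(C)=C/[C@H]2O[Si](C(C)(C)C)(C(C)(C)C)OC1
F12 | step 6 | {3-[(tert-butyldimethylsilyl)oxy]prop-1-yn-1-yl}lithium | [Li]C#CCO[Si](C)(C)C(C)(C)C
F13 | step 6 | racemic (5E,9E)-1-[(tert-butyldimethylsilyl)oxy]-6,10-dimethyltrideca-5,9,12-trien-2-yn-4-ol | C=CC/C(C)=C/CC/C(C)=C/C(O)C#CCO[Si](C)(C)C(C)(C)C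
F14 | step 6 | (5E,9E)-1-[(tert-butyldimethylsilyl)oxy]-6,10-dimethyltrideca-5,9,12-trien-2-yn-4-one | C=CC/C(C)=C/CC/C(C)=C/C(=O)C#CCO[Si](C)(C)C(C)(C)C
F0 | step 13 | none | none
A1 | alternative 1 | methyl (2Z,4S,6E,10E)-4-acetoxy-2-(bromomethyl)-6,10-dimethyl-12-oxododeca-2,6,10-trienoate | O=C/C=C(C)/CC/C=C(C)/C[C@H](OC(C)=O)/C=C(\CBr)C(=O)OC
A2 | alternative 1 | 8α-acetoxygermacra-1(10)E,4E,11(13)-trien-12,6α-olide (6βH,7αH,8βH) | C=C1[C@@H]2[C@@H](OC(C)=O)C/C(C)=C/CC/C(C)=C/[C@H]2OC1=O
A3 | alternative 2 | 13-membered cyclic ether, O joining C6H2 and C13H2 of the chain C6–C5=C4(Me)–C3–C2–C1=C10(Me)–C9–C8(OTBS)–C7=C11(CH2OTBS)–C13 (4E, 1(10)E, C8 cis to C13, 8S) | O1C/C=C(C)/CC/C=C(C)/C[C@H](O[Si](C)(C)C(C)(C)C)/C=C(CO[Si](C)(C)C(C)(C)C)\C1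
A4 | alternative 2 | 8α,12-bis(TBSO)germacra-1(10)E,4E,11(13)-trien-6α-ol (7αH) | C=C(CO[Si](C)(C)C(C)(C)C)[C@@H]1[C@@H](O[Si](C)(C)C(C)(C)C)C/C(C)=C/CC/C(C)=C/[C@H]1O
A5 | alternative 3 | (4S,6E,10E)-6,10-dimethyl-12-oxododeca-6,10-dien-2-yne-1,4-diyl diacetate | O=C/C=C(C)/CC/C=C(C)/C[C@H](OC(C)=O)C#CCOC(C)=O
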